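**Retrosynthetic overview**

1. Feature: in ring A the C3 acetoxy group sits β to the C19 formyl carbon on quaternary C4 (O–C3–C4–C19=O), an aldol retron. Ring A is therefore opened at C3–C4 to a ring B bromo ester aldehyde (C4 ester enolate + C3 aldehyde) and closed forward with SmI2 as an intramolecular Reformatsky reaction.
2. C18 is added after the closure. A C4 enolate that already carries C18 would keep C5–H eclipsed with the enolate (allylic 1,3-strain) and leave the ester equatorial, the wrong C4 epimer. α-Face C-methylation of the 3β-hydroxy ester dianion instead gives the axial C19 ester. Then C19 ester → CHO, O3 acetylation, O15 desilylation.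
3. Ring B precursor: C8=CH2 by Wittig; C1–C3 arm by Sakurai allylation at C10 (anti to the C5 arm) and hydroboration–oxidation; C9 side chain by α-iodination and B-alkyl Suzuki coupling with the diene from (E)-3-methylpent-2-en-4-yn-1-ol.
4. C5 stereocentre (source of all others): CBS reduction of 2-methylcyclohex-2-en-1-one, Johnson–Claisen chirality transfer, allylic oxidation to the 4-substituted 3-methylcyclohexenone.
5. Ring order: ring B is carried from the first step; ring A is formed in step 13.

Key step: step 13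

Remark: labdane numbering is used for every intermediate, β being the face that carries the C10 methyl (C20); O15 is carried as its tert-butyldiphenylsilyl (TBDPS) ether, chosen for its stability to TiCl4.

**Route**

Step 1
Reactants: 1 2-methylcyclohex-2-en-1-one
Product: 2 (S)-2-methylcyclohex-2-en-1-ol
Conditions: (R)-2-methyl-CBS-oxazaborolidine (10 mol %), BH3·SMe2, THF, −20 °C
Reagents that add atoms: none
Why: Corey–Bakshi–Shibata reduction, in which the trisubstituted alkenyl arm of the enone acts as the large group, so the (R)-catalyst should deliver hydride to the face that gives the (S)-carbinol, whose configuration is later relayed to C5.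

Step 2
Reactants: 2 (S)-2-methylcyclohex-2-en-1-ol; 3 trimethyl orthoacetate
Product: 5 methyl 2-[(1S)-2-methylcyclohex-2-en-1-yl]acetate, via ketene acetal 4 (not isolated)
Conditions: EtCO2H (cat.), xylene, 140 °C, MeOH distilled off
Reagents that add atoms: none
Why: Johnson–Claisen rearrangement, in which the suprafacial [3,3] shift of ketene acetal 4 across the ring transfers the carbinol configuration to the new C5–C4 bond (C5 S) and moves the alkene to C9=C10.

Step 3
Reactants: 5 methyl 2-[(1S)-2-methylcyclohex-2-en-1-yl]acetate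
Product: 6 methyl 2-[(1S)-2-methyl-4-oxocyclohex-2-en-1-yl]acetate
Conditions: Rh2(cap)4 (dirhodium tetrakis(caprolactamate), 1 mol %), t-BuOOH (70% in water), K2CO3, CH2Cl2, 23 °C
Reagents that add atoms: tert-butyl hydroperoxide, CC(C)(C)OO
Why: Rh2(cap)4-catalysed allylic C–H oxidation (known for 1-alkylcyclohexenes), in which hydrogen abstraction is expected at the open C8 methylene next to the CH terminus of the alkene and not at the shielded tertiary C5–H, so the enone forms without touching C5.

Step 4
Reactants: 6 methyl 2-[(1S)-2-methyl-4-oxocyclohex-2-en-1-yl]acetate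
Product: 7 methyl 2-[(1S)-3-iodo-2-methyl-4-oxocyclohex-2-en-1-yl]acetate
Conditions: I2, pyridine, DMAP (cat.), CH2Cl2, 23 °C
Reagents that add atoms: iodine, II
Why: α-iodination of an enone by the iodine–pyridine (Johnson) protocol, in which conjugate addition of the amine, iodination of the enolate at C9 and elimination install the vinyl iodide needed for cross-coupling.

Step 5
Reactants: 8 (E)-3-methylpent-2-en-4-yn-1-ol
Product: 9 tert-butyl{[(2E)-3-methylpent-2-en-4-yn-1-yl]oxy}diphenylsilane
Conditions: TBDPSCl, imidazole, CH2Cl2, 0 → 23 °C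
Reagents that add atoms: tert-butyl(chloro)diphenylsilane, CC(C)(C)[Si](Cl)(c1ccccc1)c1ccccc1
Why: standard silylation of a primary allylic alcohol, giving an ether that should withstand TiCl4, LiN(iPr)2, SmI2 and LiAlH4 later on.

Step 6
Reactants: 9 tert-butyl{[(2E)-3-methylpent-2-en-4-yn-1-yl]oxy}diphenylsilane
Product: 10 tert-butyl{[(2E)-3-methylpenta-2,4-dien-1-yl]oxy}diphenylsilane
Conditions: H2 (1 atm), Pd/CaCO3 poisoned with Pb(OAc)2 (Lindlar catalyst), quinoline, hexane, 23 °C
Reagents that add atoms: none
Why: Lindlar semihydrogenation of the terminal alkyne should stop at the vinyl group and leave the (E)-trisubstituted alkene, the future C13=C14, unchanged.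

Step 7
Reactants: 10 tert-butyl{[(2E)-3-methylpenta-2,4-dien-1-yl]oxy}diphenylsilane; 7 methyl 2-[(1S)-3-iodo-2-methyl-4-oxocyclohex-2-en-1-yl]acetate
Product: 12 methyl 2-[(1S)-3-[(3E)-5-(TBDPS-oxy)-3-methylpent-3-en-1-yl]-2-methyl-4-oxocyclohex-2-en-1-yl]acetate, via B-alkyl-9-BBN 11 (not isolated)
Conditions: 9-BBN, THF, 0 → 23 °C; then 7, PdCl2(dppf) (5 mol %), AsPh3, Cs2CO3, DMF/THF/H2O, 23 °C
Reagents that add atoms: none
Why: anti-Markovnikov hydroboration of the monosubstituted terminus of the 1,3-diene with 9-BBN (the trisubstituted alkene is far slower) followed by B-alkyl Suzuki–Miyaura coupling with the α-iodoenone forms C9–C11 with the (E)-alkene intact.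

Step 8
Reactants: 12 methyl 2-[(1S)-3-[(3E)-5-(TBDPS-oxy)-3-methylpent-3-en-1-yl]-2-methyl-4-oxocyclohex-2-en-1-yl]acetate; 13 allyltrimethylsilane
Product: 15 ring B ketone (C8=O; C5 CH2CO2Me arm β; C10 methyl β and allyl α; C9 side chain β), via trichlorotitanium enolate 14 (not isolated)
Conditions: TiCl4, CH2Cl2, −78 °C; aq. NaHCO3; then NaOMe (cat.), MeOH, 23 °C
Reagents that add atoms: none
Why: Hosomi–Sakurai conjugate allylation, in which the allylsilane adds axially to C10 anti to the C5 arm (pseudoaxial to avoid A(1,2) strain with the C10 methyl) so that the allyl group ends α and the methyl β, while axial protonation of enolate 14 and the brief methoxide equilibration place the C9 chain equatorial (β).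

Step 9
Reactants: 15 ring B ketone
Product: 16 ring B C8-methylene ester (C8=CH2; configuration as in 15)
Conditions: Ph3PCH3Br, KOtBu, THF, 0 → 40 °C
Reagents that add atoms: methyltriphenylphosphonium bromide, C[P+](c1ccccc1)(c1ccccc1)c1ccccc1.[Br-]
Why: Wittig methylenation of the hindered C8 ketone, under which C9 stays at its more stable equatorial configuration and the methyl ester is not attacked by the non-stabilised ylide at this temperature.

Step 10
Reactants: 16 ring B C8-methylene ester
Product: 18 ring B α-bromo ester (C5–CHBr–CO2Me; mixture at C4), via ketene silyl acetal 17 (not isolated)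
Conditions: LiN(iPr)2 (LDA), Me3SiCl, THF, −78 °C; then NBS, −78 → −40 °C
Reagents that add atoms: N-bromosuccinimide, O=C1CCC(=O)N1Br
Why: ester enolisation with in-situ silylation gives ketene silyl acetal 17, which NBS should brominate at C4 at −78 °C faster than it touches any alkene; the C4 epimers are used together because both give the same enolate in step 13.

Step 11
Reactants: 18 ring B α-bromo ester
Product: 20 ring B bromo ester alcohol (C10–CH2CH2CH2OH), via trialkylborane 19 (not isolated)
Conditions: Sia2BH (from BH3·SMe2 and 2-methylbut-2-ene), THF, 0 °C; then H2O2, pH 7 phosphate buffer, 0 → 23 °C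
Reagents that add atoms: hydrogen peroxide, OO
Why: Brown hydroboration–oxidation, in which the bulky dialkylborane adds to the monosubstituted allyl terminus much faster than to the hindered 1,1-disubstituted or the trisubstituted alkene, and buffered peroxide oxidation should spare the hindered secondary α-bromo ester.

Step 12
Reactants: 20 ring B bromo ester alcohol
Product: 21 ring B bromo ester aldehyde (C10–CH2CH2CHO; C8=CH2; full side chain; mixture at C4)
Conditions: Dess–Martin periodinane, NaHCO3, CH2Cl2, 0 → 23 °C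
Reagents that add atoms: none
Why: Dess–Martin oxidation converts the primary alcohol into the aldehyde under neutral conditions that leave the α-bromo ester and the silyl ether intact.

Step 13
Reactants: 21 ring B bromo ester aldehyde
Product: 23 methyl 3β-hydroxy-15-(TBDPS-oxy)-4-demethyl-labda-8(17),13E-diene-4α-carboxylate (C4–H β; trans-decalin), via samarium ester enolate 22 (not isolated)
Conditions: SmI2 (2.5 equiv), THF, −78 °C, slow addition of 21 (0.01 M); sat. aq. NH4Cl at −78 °C
Reagents that add atoms: none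
Why: SmI2 (divalent samarium) cleaves the C4–Br bond by two single-electron transfers and gives the trivalent samarium ester enolate 22, which adds to the C3 aldehyde; this is the samarium diiodide-mediated intramolecular Reformatsky reaction, known for closing carbocycles from α-bromo esters and tethered aldehydes. Ring A closes by a 6-(enolexo)-exo-trig aldol addition that forms C3–C4; because the C10–C1 and C5–C4 bonds are both equatorial on the ring B chair, only a chair-like trans-decalin transition state is available. C4: both bromide epimers give the same planar enolate, and allylic 1,3-strain keeps C5–H eclipsed with the enolate double bond, which should place the ester equatorial (4α) and the hydrogen axial (this centre is reset in step 14, so its epimer would do no harm). C3: the solvated O–Sm group should lie trans to the branched C5 substituent and bind the aldehyde oxygen in a Zimmerman–Traxler chair fused trans to the forming ring, so the oxygen is equatorial (3β); an open transition state would also favour the equatorial oxygen. The step needs 3β selectivity and reduction of C–Br in preference to the aldehyde: the first rests on the chelated chair fixed by the trans-diequatorial tether points on ring B, the second on the much faster electron transfer to α-bromo esters at −78 °C without HMPA. The samarium alkoxide is a poor leaving group and the quench is cold, so dehydration to the enoate is not expected.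

Step 14
Reactants: 23 methyl 3β-hydroxy-15-(TBDPS-oxy)-4-demethyl-labda-8(17),13E-diene-4α-carboxylate
Product: 25 methyl 3β-hydroxy-15-(TBDPS-oxy)labda-8(17),13E-dien-19-oate, via dilithio dianion 24 (not isolated)
Conditions: LiN(iPr)2 (2.5 equiv), THF, −78 → −20 °C; then MeI, DMPU, −78 → −20 °C; aq. NH4Cl
Reagents that add atoms: iodomethane, CI
Why: Fráter–Seebach alkylation, in which the chelated dianion 24 is methylated at C4 from the α face, anti to the axial C10 methyl and to the syn-axial H2β, so the new methyl (C18) is equatorial and the ester (C19) axial, cis to the 3β-oxygen.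

Step 15
Reactants: 25 methyl 3β-hydroxy-15-(TBDPS-oxy)labda-8(17),13E-dien-19-oate
Product: 26 15-(TBDPS-oxy)labda-8(17),13E-diene-3β,19-diol
Conditions: LiAlH4, THF, 0 → 66 °C
Reagents that add atoms: none
Why: hydride reduction of the hindered axial ester to the primary alcohol with LiAlH4 affects no stereocentre and leaves the alkenes and the silyl ether alone.

Step 16
Reactants: 26 15-(TBDPS-oxy)labda-8(17),13E-diene-3β,19-diol
Product: 27 3β-hydroxy-15-(TBDPS-oxy)labda-8(17),13E-dien-19-al
Conditions: TEMPO (10 mol %), PhI(OAc)2, CH2Cl2, 23 °C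
Reagents that add atoms: none
Why: oxoammonium (TEMPO/PhI(OAc)2) oxidation is strongly selective for the primary C19 alcohol over the hindered secondary 3β-alcohol and stops at the aldehyde, which cannot enolise because C4 is quaternary.

Step 17
Reactants: 27 3β-hydroxy-15-(TBDPS-oxy)labda-8(17),13E-dien-19-al
Product: 28 3β-acetoxy-15-(TBDPS-oxy)labda-8(17),13E-dien-19-al
Conditions: Ac2O, pyridine, DMAP (cat.), CH2Cl2, 23 °C
Reagents that add atoms: acetic anhydride, CC(=O)OC(C)=O
Why: DMAP-catalysed acylation of the equatorial 3β-alcohol, under which the non-enolisable aldehyde is inert and the mild base should not trigger retro-aldol cleavage.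

Step 18
Reactants: 28 3β-acetoxy-15-(TBDPS-oxy)labda-8(17),13E-dien-19-al
Product: 29 3β-acetoxy-15-hydroxylabda-8(17),13E-dien-19-al (target)
Conditions: Bu4NF, AcOH, THF, 23 °C
Reagents that add atoms: none
Why: fluoride cleavage of the silyl ether, buffered with acetic acid so that the acetate and the aldehyde survive, releases the C15 allylic alcohol.

**Compound list**

1 | 2-methylcyclohex-2-en-1-one | CC1=CCCCC1=O | starting material
2 | (S)-2-methylcyclohex-2-en-1-ol | O[C@H]1CCCC=C1C | intermediate
3 | trimethyl orthoacetate (1,1,1-trimethoxyethane) | CC(OC)(OC)OC | starting material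
4 | ketene acetal, 1-methoxy-1-{[(1S)-2-methylcyclohex-2-en-1-yl]oxy}ethene | C=C(OC)O[C@H]1CCCC=C1C | intermediate (not isolated)
5 | methyl 2-[(1S)-2-methylcyclohex-2-en-1-yl]acetate | COC(=O)C[C@@H]1CCCC=C1C | intermediate
6 | methyl 2-[(1S)-2-methyl-4-oxocyclohex-2-en-1-yl]acetate | COC(=O)C[C@@H]1CCC(=O)C=C1C | intermediate
7 | methyl 2-[(1S)-3-iodo-2-methyl-4-oxocyclohex-2-en-1-yl]acetate | COC(=O)C[C@@H]1CCC(=O)C(I)=C1C | intermediate
8 | (E)-3-methylpent-2-en-4-yn-1-ol | C#C/C(C)=C/CO | starting material
9 | tert-butyl{[(2E)-3-methylpent-2-en-4-yn-1-yl]oxy}diphenylsilane | C#C/C(C)=C/CO[Si](c1ccccc1)(c1ccccc1)C(C)(C)C | intermediate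
10 | tert-butyl{[(2E)-3-methylpenta-2,4-dien-1-yl]oxy}diphenylsilane | C=C/C(C)=C/CO[Si](c1ccccc1)(c1ccccc1)C(C)(C)C | intermediate
11 | 9-[(3E)-5-(TBDPS-oxy)-3-methylpent-3-en-1-yl]-9-borabicyclo[3.3.1]nonane | CC(C)(C)[Si](OC/C=C(C)/CCB1C2CCCC1CCC2)(c1ccccc1)c1ccccc1 | intermediate (not isolated)
12 | methyl 2-[(1S)-3-[(3E)-5-(TBDPS-oxy)-3-methylpent-3-en-1-yl]-2-methyl-4-oxocyclohex-2-en-1-yl]acetate | COC(=O)C[C@@H]1CCC(=O)C(CC/C(C)=C/CO[Si](c2ccccc2)(c2ccccc2)C(C)(C)C)=C1C | intermediate
13 | allyltrimethylsilane | C=CC[Si](C)(C)C | starting material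
14 | trichlorotitanium enolate of 15 (O–TiCl3 on C8; C8=C9; C10 allyl α, methyl β) | COC(=O)C[C@@H]1CCC(O[Ti](Cl)(Cl)Cl)=C(CC/C(C)=C/CO[Si](c2ccccc2)(c2ccccc2)C(C)(C)C)[C@@]1(C)CC=C | intermediate (not isolated)
15 | ring B ketone, methyl 2-[2-allyl-2-methyl-4-oxo-3-((3E)-5-(TBDPS-oxy)-3-methylpent-3-enyl)cyclohexyl]acetate (C5 arm β; C10 methyl β, allyl α; C9 chain β) | O=C1CC[C@@H](CC(=O)OC)[C@](C)(CC=C)[C@H]1CC/C(C)=C/CO[Si](c1ccccc1)(c1ccccc1)C(C)(C)C | intermediate
16 | ring B C8-methylene ester (as 15 with C8=CH2) | C=C1CC[C@@H](CC(=O)OC)[C@](C)(CC=C)[C@H]1CC/C(C)=C/CO[Si](c1ccccc1)(c1ccccc1)C(C)(C)C | intermediate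
17 | ketene methyl trimethylsilyl acetal of 16 (C4=C19(OMe)OSiMe3; E/Z mixture) | C=C1CC[C@@H](C=C(OC)O[Si](C)(C)C)[C@](C)(CC=C)[C@H]1CC/C(C)=C/CO[Si](c1ccccc1)(c1ccccc1)C(C)(C)C | intermediate (not isolated)
18 | ring B α-bromo ester (C5–CHBr–CO2Me; mixture at C4) | C=C1CC[C@@H](C(Br)C(=O)OC)[C@](C)(CC=C)[C@H]1CC/C(C)=C/CO[Si](c1ccccc1)(c1ccccc1)C(C)(C)C | intermediate
19 | trialkylborane, bis(3-methylbutan-2-yl)[3-(ring B C10)propyl]borane | C=C1CC[C@@H](C(Br)C(=O)OC)[C@](C)(CCCB(C(C)C(C)C)C(C)C(C)C)[C@H]1CC/C(C)=C/CO[Si](c1ccccc1)(c1ccccc1)C(C)(C)C | intermediate (not isolated)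
20 | ring B bromo ester alcohol (C10–CH2CH2CH2OH) | C=C1CC[C@@H](C(Br)C(=O)OC)[C@](C)(CCCO)[C@H]1CC/C(C)=C/CO[Si](c1ccccc1)(c1ccccc1)C(C)(C)C | intermediate
21 | ring B bromo ester aldehyde (C10–CH2CH2CHO; C8=CH2; mixture at C4) | C=C1CC[C@@H](C(Br)C(=O)OC)[C@](C)(CCC=O)[C@H]1CC/C(C)=C/CO[Si](c1ccccc1)(c1ccccc1)C(C)(C)C | intermediate
22 | samarium ester enolate (C4=C19(OMe)O–SmI2) | C=C1CC[C@@H](C=C(OC)O[Sm](I)I)[C@](C)(CCC=O)[C@H]1CC/C(C)=C/CO[Si](c1ccccc1)(c1ccccc1)C(C)(C)C | intermediate (not isolated)
23 | methyl 3β-hydroxy-15-(TBDPS-oxy)-4-demethyl-labda-8(17),13E-diene-4α-carboxylate (C4–H β; 5α-H, 9α-H, 10β-CH3) | C=C1CC[C@H]2[C@H](C(=O)OC)[C@@H](O)CC[C@]2(C)[C@H]1CC/C(C)=C/CO[Si](c1ccccc1)(c1ccccc1)C(C)(C)C | intermediate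
24 | dilithio dianion of 23 (O3–Li; C4=C19(OMe)OLi) | C=C1CC[C@H]2C(=C(OC)O[Li])[C@@H](O[Li])CC[C@]2(C)[C@H]1CC/C(C)=C/CO[Si](c1ccccc1)(c1ccccc1)C(C)(C)C | intermediate (not isolated)
25 | methyl 3β-hydroxy-15-(TBDPS-oxy)labda-8(17),13E-dien-19-oate | C=C1CC[C@H]2[C@@](C)(C(=O)OC)[C@@H](O)CC[C@]2(C)[C@H]1CC/C(C)=C/CO[Si](c1ccccc1)(c1ccccc1)C(C)(C)C | intermediate
26 | 15-(TBDPS-oxy)labda-8(17),13E-diene-3β,19-diol | C=C1CC[C@H]2[C@@](C)(CO)[C@@H](O)CC[C@]2(C)[C@H]1CC/C(C)=C/CO[Si](c1ccccc1)(c1ccccc1)C(C)(C)C | intermediate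
27 | 3β-hydroxy-15-(TBDPS-oxy)labda-8(17),13E-dien-19-al | C=C1CC[C@H]2[C@@](C)(C=O)[C@@H](O)CC[C@]2(C)[C@H]1CC/C(C)=C/CO[Si](c1ccccc1)(c1ccccc1)C(C)(C)C | intermediate
28 | 3β-acetoxy-15-(TBDPS-oxy)labda-8(17),13E-dien-19-al | C=C1CC[C@H]2[C@@](C)(C=O)[C@@H](OC(C)=O)CC[C@]2(C)[C@H]1CC/C(C)=C/CO[Si](c1ccccc1)(c1ccccc1)C(C)(C)C | intermediate
29 | 3β-acetoxy-15-hydroxylabda-8(17),13E-dien-19-al | C=C1CC[C@H]2[C@@](C)(C=O)[C@@H](OC(C)=O)CC[C@]2(C)[C@H]1CC/C(C)=C/CO | target

**Step count and risks**

Total: 18 steps. Longest linear sequence: 16 steps (1–4, then 7–18); steps 5–6 form the side-chain branch.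

Steps most likely to fail:

- Step 8 (Sakurai allylation of the tetrasubstituted enone). Attack at the congested C10 may be slow, and TiCl4 may meanwhile ionise the allylic silyl ether or let the side-chain alkene add to the activated enone. Fallback, from 12 back to 15: 1,2-addition of the allylcerium reagent (allylMgBr, CeCl3, THF, −78 °C) to the C8 ketone, expected from the α face opposite the pseudoaxial C5 arm, gives the tertiary C8 allyl carbinol F1. Deprotonation with KN(SiMe3)2 and 18-crown-6 (THF, 0 → 23 °C) then triggers an anionic oxy-Cope rearrangement that carries the allyl group suprafacially from C8 to C10; protonation of the resulting enolate returns 15.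

- Step 13 (key step). Facial control at C3 may be lost if the addition runs through an open instead of a chelated transition state, and the samarium enolate may be protonated before it closes the ring. Fallback, from 23 (taken as whatever mixture of C3 and C4 epimers forms) to 25, bypassing step 14: Dess–Martin oxidation gives the β-keto ester F2. C-methylation (K2CO3, MeI, acetone) from the α face, anti to the C10 methyl, gives the 4α-methyl-4β-methoxycarbonyl 3-ketone F3. NaBH4 (MeOH, 0 °C) then delivers hydride axially from the α face and gives 25.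

- Step 14 (dianion methylation). Removal of the shielded axial C4–H may be incomplete, or ring A may reopen by retro-aldol at the lithium aldolate stage before the dianion forms. Fallback, from 23 to 25: silylation of O3 (Et3SiOTf, 2,6-lutidine, CH2Cl2) gives the 3-O-triethylsilyl ether F4, which cannot undergo retro-aldol. Methylation of its monoenolate (LiN(iPr)2, THF/DMPU, MeI), again from the α face, gives the 4α-methyl silyl ether F5; β-elimination is disfavoured because the equatorial C3–O bond lies near the enolate plane. Selective removal of the triethylsilyl group (PPTS, MeOH, 0 °C) returns 25.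

Further compounds
F1 | step 8 | tertiary C8 allyl carbinol, methyl 2-[(1S)-4-allyl-4-hydroxy-2-methyl-3-((3E)-5-(TBDPS-oxy)-3-methylpent-3-enyl)cyclohex-2-en-1-yl]acetate (allyl α, OH β) | COC(=O)C[C@@H]1CC[C@@](O)(CC=C)C(CC/C(C)=C/CO[Si](c2ccccc2)(c2ccccc2)C(C)(C)C)=C1C
F2 | step 13 | β-keto ester, methyl 3-oxo-15-(TBDPS-oxy)-4-demethyl-labda-8(17),13E-diene-4-carboxylate (C4 epimers/enol) | C=C1CC[C@H]2C(C(=O)OC)C(=O)CC[C@]2(C)[C@H]1CC/C(C)=C/CO[Si](c1ccccc1)(c1ccccc1)C(C)(C)C
F3 | step 13 | methyl 3-oxo-15-(TBDPS-oxy)labda-8(17),13E-dien-19-oate | C=C1CC[C@H]2[C@@](C)(C(=O)OC)C(=O)CC[C@]2(C)[C@H]1CC/C(C)=C/CO[Si](c1ccccc1)(c1ccccc1)C(C)(C)C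
F4 | step 14 | 3-O-triethylsilyl ether of 23 | C=C1CC[C@H]2[C@H](C(=O)OC)[C@@H](O[Si](CC)(CC)CC)CC[C@]2(C)[C@H]1CC/C(C)=C/CO[Si](c1ccccc1)(c1ccccc1)C(C)(C)C
F5 | step 14 | 3-O-triethylsilyl ether of 25 | C=C1CC[C@H]2[C@@](C)(C(=O)OC)[C@@H](O[Si](CC)(CC)CC)CC[C@]2(C)[C@H]1CC/C(C)=C/CO[Si](c1ccccc1)(c1ccccc1)C(C)(C)C
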